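**Retrosynthetic overview**
- The strategy rests on ring B. Its four adjacent C–Br carbons C3'–C6' form a symmetric tetrabromobutadiene. The two carbons that close it, C1' (OAr) and C2' (OH), sit at the oxidation level of the CH2–CO2H unit of an aryloxyacetic acid.
- Cutting C1'–C6' and C2'–C3' (retro-[4+2], with SO2 and silanol restored) gives tetrabromothiophene 1,1-dioxide and the bis(trimethylsilyl) ketene acetal of (3,5-dibromo-2-methoxyphenoxy)acetic acid.
- The ArO–C1' bond goes back to an SN2 alkylation of 3,5-dibromo-2-methoxyphenol with ethyl bromoacetate. The phenol comes from 3,5-dibromosalicylaldehyde by O-methylation and Baeyer–Villiger oxidation.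
- Ring order: ring A is bought with both bromines in place and ring B is assembled last. No halogenation and no aryl ether coupling has to be run in the presence of C–Br bonds.

Key step: step 9

Remark: primed locants refer to ring B (C1' carries the aryloxy oxygen, C2' the hydroxyl). The target is achiral. Compounds 14 and 15 form racemic, and their configuration is left open because aromatisation erases it.

**Step 1**
Reactants: 1 3,5-dibromosalicylaldehyde
Product: 2 3,5-dibromo-2-methoxybenzaldehyde
Conditions: MeI (1.5 equiv), K2CO3, DMF, rt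
Reagents that add atoms: iodomethane, CI
Why: Williamson O-methylation (SN2 on MeI) of the acidic phenol, under a carbonate base that leaves the non-enolisable aldehyde and the aryl bromides untouched.

**Step 2**
Reactants: 2 3,5-dibromo-2-methoxybenzaldehyde
Product: 3 3,5-dibromo-2-methoxyphenyl formate
Conditions: mCPBA (1.5 equiv), CH2Cl2, rt → 40 °C
Reagents that add atoms: 3-chloroperbenzoic acid, O=C(OO)c1cccc(Cl)c1
Why: Baeyer–Villiger oxidation in which the aryl group, made a good migrating group by its ortho-methoxy donor, should shift to oxygen in preference to hydride, while C–Br and OMe are inert to peracid.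

**Step 3**
Reactants: 3 3,5-dibromo-2-methoxyphenyl formate
Product: 4 3,5-dibromo-2-methoxyphenol
Conditions: MeOH, Et3N (cat.), rt
Reagents that add atoms: none
Why: Base-catalysed transesterification, since an aryl formate is an activated ester that hands its formyl group to methanol at room temperature without affecting anything else.

**Step 4**
Reactants: 4 3,5-dibromo-2-methoxyphenol; 5 ethyl bromoacetate
Product: 6 ethyl (3,5-dibromo-2-methoxyphenoxy)acetate
Conditions: K2CO3, acetone, reflux
Reagents that add atoms: none
Why: Williamson ether synthesis, in which the phenoxide displaces bromide from the primary α-bromo ester, so the future diaryl ether C–O bond is made at an sp3 carbon and no aryl bromide takes part.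

**Step 5**
Reactants: 6 ethyl (3,5-dibromo-2-methoxyphenoxy)acetate
Product: 7 (3,5-dibromo-2-methoxyphenoxy)acetic acid
Conditions: LiOH, THF/H2O, rt; then 1 M HCl
Reagents that add atoms: lithium hydroxide, [Li+].[OH-]
Why: Ordinary ester saponification by acyl–oxygen cleavage, to which the aryl ethers and aryl bromides are inert at room temperature.

**Step 6**
Reactants: 7 (3,5-dibromo-2-methoxyphenoxy)acetic acid
Product: 8 trimethylsilyl (3,5-dibromo-2-methoxyphenoxy)acetate
Conditions: HN(SiMe3)2 (0.6 equiv), PhMe, 80 °C; evaporate, use crude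
Reagents that add atoms: hexamethyldisilazane, C[Si](C)(C)N[Si](C)(C)C
Why: Silylation of a carboxylic acid with a disilazane, chosen because the only by-product is a gas and the crude silyl ester is dry and salt-free for the enolisation.

**Step 7**
Reactants: 8 trimethylsilyl (3,5-dibromo-2-methoxyphenoxy)acetate
Product: 10 2-(3,5-dibromo-2-methoxyphenoxy)-1,1-bis(trimethylsilyloxy)ethene, via lithium enolate 9 (not isolated)
Conditions: Me3SiCl (1.3 equiv), LiN(SiMe3)2 (1.1 equiv, added last), THF, −78 → 0 °C; evaporate, dry pentane, filter under Ar; use crude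
Reagents that add atoms: chlorotrimethylsilane, C[Si](C)(C)Cl
Why: Standard amide-base enolisation and O-silylation of a silyl ester to a ketene bis(silyl) acetal, where the α-aryloxy C–H is acidic enough for LiN(SiMe3)2, a base too weak to metalate ring A at C4–H between the two bromines and unable to undergo Br/Li exchange, and enolate 9 is trapped at once by the chlorosilane already present.

**Step 8**
Reactants: 11 tetrabromothiophene
Product: 13 tetrabromothiophene 1,1-dioxide, via tetrabromothiophene 1-oxide 12 (not isolated)
Conditions: H2O2 (50% aq.), (CF3CO)2O (excess), CH2Cl2, 0 °C → rt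
Reagents that add atoms: hydrogen peroxide, OO (its oxygen is delivered through trifluoroperacetic acid, OOC(=O)C(F)(F)F, made in the flask with trifluoroacetic anhydride)
Why: Electrophilic peracid oxidation of thiophene sulfur to the sulfone, which on this very electron-poor ring needs the strongest common peracid, while full bromine substitution slows self-dimerisation of 12 and 13.

**Step 9**
Reactants: 10 2-(3,5-dibromo-2-methoxyphenoxy)-1,1-bis(trimethylsilyloxy)ethene; 13 tetrabromothiophene 1,1-dioxide
Product: 16 3,4,5,6-tetrabromo-2-(3,5-dibromo-2-methoxyphenoxy)phenyl trimethylsilyl ether, via bridged sulfone adduct 14 (not isolated), via bis(silyloxy)cyclohexadiene 15 (not isolated)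
Conditions: 13 (1.0 equiv), 10 (1.5 equiv), 2,6-di-tert-butyl-4-methylpyridine (0.1 equiv), dry PhMe, 0 °C → rt, then 110 °C, slow Ar sweep; evaporate, use crude
Reagents that add atoms: none
Why: Proposed new method: the low-LUMO, s-cis-locked diene 13 should add the electron-rich C=C of 10 across C2/C5 in an inverse-electron-demand [4+2] cycloaddition (concerted, or through a short-lived zwitterion that collapses at the same termini), forming C1'–C6' and C2'–C3' and giving the bridged sulfone 14. Cheletropic loss of SO2 from 14 gives cyclohexadiene 15, and 1,2-loss of trimethylsilanol across C1'–H/C2'–OSi is the only aromatising exit, because the ketal carbon bears no hydrogen with which the aryloxy group could leave; if the ketal were hydrolysed first, the resulting dienone would tautomerise to the same phenol. The closest known reaction types are the Diels–Alder/SO2-extrusion annulation of tetrahalothiophene 1,1-dioxides with alkenes and alkynes, and the cycloaddition of ketene acetals to 2-pyrones or 1,2,4-triazines followed by loss of a small molecule and an alcohol. Ring B is the only ring closed, by an intermolecular [4+2] mode with four carbons from 13 and two from 10. The stereocentres of 14 and 15 (the bridgeheads and C1') arise racemic and uncontrolled, and all vanish on aromatisation. Regiochemistry does not arise because 13 is C2v-symmetric; the selectivity required is bonding at C2/C5 instead of Mukaiyama–Michael addition at C3 or attack at bromine, and it is favoured by the non-polar medium and the absence of Lewis acid and fluoride, which keep 10 a neutral π-donor and not a free enolate.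

**Step 10**
Reactants: 16 3,4,5,6-tetrabromo-2-(3,5-dibromo-2-methoxyphenoxy)phenyl trimethylsilyl ether
Product: 17 3,4,5,6-tetrabromo-2-(3,5-dibromo-2-methoxyphenoxy)phenol (CNP0187182.0)
Conditions: HCl (cat.), THF/H2O, rt
Reagents that add atoms: none
Why: Acid-catalysed hydrolysis of an aryl trimethylsilyl ether, made very easy by the acidic tetrabromophenol leaving group, under conditions to which the methyl ether, the diaryl ether and all six C–Br bonds are inert.

**Compound list**
1 | 3,5-dibromosalicylaldehyde | O=Cc1cc(Br)cc(Br)c1O | starting material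
2 | 3,5-dibromo-2-methoxybenzaldehyde | COc1c(Br)cc(Br)cc1C=O | intermediate
3 | 3,5-dibromo-2-methoxyphenyl formate | COc1c(Br)cc(Br)cc1OC=O | intermediate
4 | 3,5-dibromo-2-methoxyphenol | COc1c(Br)cc(Br)cc1O | intermediate
5 | ethyl bromoacetate | CCOC(=O)CBr | starting material
6 | ethyl (3,5-dibromo-2-methoxyphenoxy)acetate | CCOC(=O)COc1cc(Br)cc(Br)c1OC | intermediate
7 | (3,5-dibromo-2-methoxyphenoxy)acetic acid | COc1c(Br)cc(Br)cc1OCC(=O)O | intermediate
8 | trimethylsilyl (3,5-dibromo-2-methoxyphenoxy)acetate | COc1c(Br)cc(Br)cc1OCC(=O)O[Si](C)(C)C | intermediate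
9 | lithium enolate of 8 (geometry open, without consequence after silylation; not isolated) | COc1c(Br)cc(Br)cc1OC=C([O-])O[Si](C)(C)C.[Li+] | intermediate
10 | 2-(3,5-dibromo-2-methoxyphenoxy)-1,1-bis(trimethylsilyloxy)ethene | COc1c(Br)cc(Br)cc1OC=C(O[Si](C)(C)C)O[Si](C)(C)C | intermediate
11 | tetrabromothiophene | Brc1sc(Br)c(Br)c1Br | starting material
12 | tetrabromothiophene 1-oxide (not isolated) | O=S1C(Br)=C(Br)C(Br)=C1Br | intermediate
13 | tetrabromothiophene 1,1-dioxide | O=S1(=O)C(Br)=C(Br)C(Br)=C1Br | intermediate
14 | 1,2,3,4-tetrabromo-5-(3,5-dibromo-2-methoxyphenoxy)-6,6-bis(trimethylsilyloxy)-7-thiabicyclo[2.2.1]hept-2-ene 7,7-dioxide (racemic, endo/exo open; not isolated) | O=S1(=O)C2(Br)C(Br)=C(Br)C1(Br)C(Oc1cc(Br)cc(Br)c1OC)C2(O[Si](C)(C)C)O[Si](C)(C)C | intermediate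
15 | 1,2,3,4-tetrabromo-5-(3,5-dibromo-2-methoxyphenoxy)-6,6-bis(trimethylsilyloxy)cyclohexa-1,3-diene (racemic; not isolated) | BrC1=C(Br)C(Br)=C(Br)C(O[Si](C)(C)C)(O[Si](C)(C)C)C1Oc1cc(Br)cc(Br)c1OC | intermediate
16 | 3,4,5,6-tetrabromo-2-(3,5-dibromo-2-methoxyphenoxy)phenyl trimethylsilyl ether | COc1c(Br)cc(Br)cc1Oc1c(O[Si](C)(C)C)c(Br)c(Br)c(Br)c1Br | intermediate
17 | 3,4,5,6-tetrabromo-2-(3,5-dibromo-2-methoxyphenoxy)phenol | COc1c(Br)cc(Br)cc1Oc1c(O)c(Br)c(Br)c(Br)c1Br | target

**Step count**
- Total step count: 10.
- Longest linear sequence: 9 (steps 1–7, 9 and 10). Step 8 is a one-step side branch.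

**Steps most likely to fail**

**Step 9 (proposed new method).**
- Risks:
  - Steric retardation of the cycloaddition between a trisubstituted dienophile and two bromine-bearing diene termini.
  - Diversion into conjugate addition, or into bromine transfer from the diene to the ketene acetal.
  - Protonolysis of the ketene acetal by the released silanol, or its capture by SO2.
- Fallback (known chemistry) sets out from 4 and returns at 17:
  - Phenol 4 is coupled by SNAr (K2CO3, DMF, 80–100 °C) with purchasable 3,5-dibromo-2-fluorobenzaldehyde (O=Cc1cc(Br)cc(Br)c1F). In this partner only fluorine is ortho to the formyl group and both bromines are meta to it. The product is 3,5-dibromo-2-(3,5-dibromo-2-methoxyphenoxy)benzaldehyde F1.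
  - Baeyer–Villiger oxidation with mCPBA leads to 3,5-dibromo-2-(3,5-dibromo-2-methoxyphenoxy)phenyl formate F2.
  - Methanolysis leads to 3,5-dibromo-2-(3,5-dibromo-2-methoxyphenoxy)phenol F3.
  - The only open ring B positions of F3, C3' and C5', are ortho and para to the free hydroxyl. Br2 (2.2 equiv) in AcOH should therefore fill just these two and give 17. Ring A lacks a free hydroxyl and offers only positions meta to its methoxy group.

**Step 7.**
- Risks:
  - Competing metalation of ring A at C4–H followed by halogen migration.
  - Silylation at carbon instead of oxygen.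
  - Hydrolysis of the product during salt removal.
- Fallback sets out from 7 and returns at 17:
  - Hard enolisation with a lithium amide is replaced by soft enolisation. Acid 7 is treated with tert-butyldimethylsilyl triflate (2.5 equiv) and Et3N in CH2Cl2.
  - This passes through tert-butyldimethylsilyl (3,5-dibromo-2-methoxyphenoxy)acetate F4 to the sturdier 2-(3,5-dibromo-2-methoxyphenoxy)-1,1-bis(tert-butyldimethylsilyloxy)ethene F5, which tolerates a quick wash and storage.
  - F5 is heated with 13 as in step 9. The sequence runs through the bridged sulfone bearing two tert-butyldimethylsilyloxy groups F6 and the corresponding 6,6-bis(tert-butyldimethylsilyloxy)cyclohexadiene F7.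
  - It ends at 3,4,5,6-tetrabromo-2-(3,5-dibromo-2-methoxyphenoxy)phenyl tert-butyldimethylsilyl ether F8, which HF·pyridine in THF converts into 17.

**Step 8.**
- Risks:
  - Stalling at the sulfoxide stage with subsequent self-dimerisation.
  - Oxidative degradation of the ring under the forcing peracid conditions.
- Fallback sets out from 11 and returns at 13:
  - Double Br/Li exchange at the two α-positions (n-BuLi, 2 equiv, THF, −78 °C) gives 3,4-dibromo-2,5-dilithiothiophene F9.
  - Me3SiCl turns F9 into 3,4-dibromo-2,5-bis(trimethylsilyl)thiophene F10.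
  - The more electron-rich and sterically shielded sulfur of F10 should be oxidised by plain mCPBA to 3,4-dibromo-2,5-bis(trimethylsilyl)thiophene 1,1-dioxide F11.
  - Ipso-bromodesilylation of F11 (Br2, AgBF4, CH2Cl2) restores the two α-bromines and delivers 13.

**Further compounds**
F1 | step 9 | 3,5-dibromo-2-(3,5-dibromo-2-methoxyphenoxy)benzaldehyde | COc1c(Br)cc(Br)cc1Oc1c(C=O)cc(Br)cc1Br
F2 | step 9 | 3,5-dibromo-2-(3,5-dibromo-2-methoxyphenoxy)phenyl formate | COc1c(Br)cc(Br)cc1Oc1c(OC=O)cc(Br)cc1Br
F3 | step 9 | 3,5-dibromo-2-(3,5-dibromo-2-methoxyphenoxy)phenol | COc1c(Br)cc(Br)cc1Oc1c(O)cc(Br)cc1Br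
F4 | step 7 | tert-butyldimethylsilyl (3,5-dibromo-2-methoxyphenoxy)acetate | COc1c(Br)cc(Br)cc1OCC(=O)O[Si](C)(C)C(C)(C)C
F5 | step 7 | 2-(3,5-dibromo-2-methoxyphenoxy)-1,1-bis(tert-butyldimethylsilyloxy)ethene | COc1c(Br)cc(Br)cc1OC=C(O[Si](C)(C)C(C)(C)C)O[Si](C)(C)C(C)(C)C
F6 | step 7 | 1,2,3,4-tetrabromo-5-(3,5-dibromo-2-methoxyphenoxy)-6,6-bis(tert-butyldimethylsilyloxy)-7-thiabicyclo[2.2.1]hept-2-ene 7,7-dioxide (racemic, endo/exo open) | O=S1(=O)C2(Br)C(Br)=C(Br)C1(Br)C(Oc1cc(Br)cc(Br)c1OC)C2(O[Si](C)(C)C(C)(C)C)O[Si](C)(C)C(C)(C)C
F7 | step 7 | 1,2,3,4-tetrabromo-5-(3,5-dibromo-2-methoxyphenoxy)-6,6-bis(tert-butyldimethylsilyloxy)cyclohexa-1,3-diene (racemic) | BrC1=C(Br)C(Br)=C(Br)C(O[Si](C)(C)C(C)(C)C)(O[Si](C)(C)C(C)(C)C)C1Oc1cc(Br)cc(Br)c1OC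
F8 | step 7 | 3,4,5,6-tetrabromo-2-(3,5-dibromo-2-methoxyphenoxy)phenyl tert-butyldimethylsilyl ether | COc1c(Br)cc(Br)cc1Oc1c(O[Si](C)(C)C(C)(C)C)c(Br)c(Br)c(Br)c1Br
F9 | step 8 | 3,4-dibromo-2,5-dilithiothiophene | [Li]c1sc([Li])c(Br)c1Br
F10 | step 8 | 3,4-dibromo-2,5-bis(trimethylsilyl)thiophene | C[Si](C)(C)c1sc([Si](C)(C)C)c(Br)c1Br
F11 | step 8 | 3,4-dibromo-2,5-bis(trimethylsilyl)thiophene 1,1-dioxide | C[Si](C)(C)C1=C(Br)C(Br)=C([Si](C)(C)C)S1(=O)=O
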